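The readings are calculated from invented constants, and the scatter is random.

In a one-step world a complex facing excess ligand decays at one constant rate, and that pseudo-first-order rule was my bench start for these flasks.

| flask | starting complex | incoming ligand | remark | time |
|---|---|---|---|---|
| oak | 20 mM | 1.3 equiv | run made earlier |  |
| maple | 20 mM | 3.5 equiv | run made earlier |  |
| teal | 20 mM | 2.00 equiv |  | 8.0 min |
| blue | 20 mM | 4.00 equiv |  | 8.0 min |

| run | time / min | complex with two exchanged / % | starting complex / % |
|---|---|---|---|
| oak | 1.00 | 37.2 | 24.3 |
| oak | 2.00 | 40.4 | 25.7 |
| oak | 3.00 | 38.4 | 23.2 |
| oak | 4.00 | 39.8 | 23.3 |
| maple | 0.500 | 63.6 | 2.1 |
| maple | 1.33 | 53.5 | 0 |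
| maple | 2.50 | 39.2 | 0 |
| maple | 4.00 | 29.2 | 1.1 |

(scatter of a reading: 1 percentage point)



- which of these holds the largest part of the starting complex at the end of teal (starting complex / complex with two exchanged / complex with three exchanged / complex with one exchanged)
- which of these holds the largest part of the starting complex at the end of blue (starting complex / complex with two exchanged / complex with three exchanged / complex with one exchanged)
- how much complex with two exchanged is there at the end of blue, in percent of the starting complex charged

In the oak run the two-exchanged complex stayed near 39.8%, while in maple the starting complex was down to 2.1% by 0.500 min and the two-exchanged complex then kept falling. So for maple and blue I took the first two exchanges as over and reckoned with the ligand they leave free. Let c be the complex with two exchanged as a fraction of the charge, and s the equivalents charged less 3. With each complex counted as two- or three-exchanged, free ligand is then s + c, and c/(s + c) falls as exp(−κst). From maple's readings at 1.33 min and 4.00 min I read κ, the third-exchange constant per unit of c and of free ligand, as 0.253 /min.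

Holding free ligand at its starting 2.00 equivalents, the bench rule puts c at 1.74% at the end of blue. But the ratio of free ligand after a full third exchange to free ligand at its start in blue, the equivalents less 3 over the equivalents less 2, is 0.500: that is half, and the rule of constant ligand stops working there. The full form, started from c = 1, gives c/(s + c) = 0.0660, so I put c at 7.07%, more than the rule gave, with the complex with three exchanged leading in blue. Teal's 2.00 equiv pays for two exchanges per complex, so I expected the complex with two exchanged to lead there.

The forecast named complex with two exchanged for teal and complex with three exchanged for blue, with 6% against my 7.07%, holding that “the two-exchanged complex slowly converts to three-exchanged”.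

Teal ended with complex with two exchanged at 64.3%. Blue ended with complex with three exchanged at 91.3% and the complex with two exchanged at 6.74%.

    complex with one exchanged + incoming ligand → leaving ligand + complex with two exchanged (k = 5.69 /M/s)
    complex with two exchanged ⇌ isomer of the product (K = 0.290, k = 0.502 /s)
    complex with two exchanged + incoming ligand → leaving ligand + complex with three exchanged (k = 0.249 /M/s)
    starting complex + incoming ligand → leaving ligand + complex with one exchanged (k = 3.69 /M/s)

The flask also holds an isomer of the product, which c does not count; at the end of blue it stood at 1.96%, beside 6.74% of the complex with two exchanged. Blue read at 20 min keeps the same s and κ, so c/(s + c) becomes 0.003165 and c becomes 0.318%. That flask gave 0.388%.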